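Which dosing leaves the most ring at 50 h?

| flask | substrate | activator | remark | time |
|---|---|---|---|---|
| ochre | 20 mM | 2 equiv | run made earlier |  |
| red | 20 mM | 1.3 equiv | run made earlier |  |
| grey | 20 mM | 3 equiv | run made earlier |  |
| eta | 20 mM | 2.00 equiv (in portions, 2, over 20 h) | first portion at the start, last at 20 h | 50 h |
| theta | 20 mM | 2.00 equiv (fed, over 20 h) | all else is in the flask from the start; the feed brings no volume worth counting | 50 h |
| gamma | 20 mM (fed, over 20 h) | 2.00 equiv | all else is in the flask from the start; the feed brings no volume worth counting | 50 h |
| beta | 20 mM | 2.00 equiv | everything together at the start | 50 h |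

| run | time / h | ring / % | substrate / % |
|---|---|---|---|
| ochre | 2.50 | 1.3 | 52.7 |
| ochre | 6.00 | 4.2 | 30.0 |
| ochre | 12.0 | 8.0 | 15.1 |
| ochre | 30.0 | 9.5 | 4.1 |
| red | 12.0 | 5.1 | 19.2 |
| red | 25.0 | 7.4 | 8.4 |
| red | 40.0 | 6.6 | 3.9 |
| red | 48.0 | 5.8 | 3.1 |
| grey | 12.0 | 10.2 | 12.8 |
| grey | 25.0 | 12.7 | 3.2 |
| grey | 40.0 | 11.4 | 1.8 |
| grey | 48.0 | 10.7 | 0.4 |

(readings scatter by 0.5 percentage points)

- the flask with the highest amount of ring, in percent of the substrate charged ("all alike" if they lie within 1.5 percentage points) (eta / theta / gamma / beta / all alike)
- final ring, as a percentage of the substrate charged, in eta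
- final ring, as a percentage of the substrate charged, in theta
- final ring, as a percentage of the substrate charged, in gamma
- final ring, as a percentage of the substrate charged, in beta



Substrate is read here as falling by two routes: second order in itself, and pseudo-first-order with activator, the branch on which this estimate counts ring. The first ochre reading gives a second-order constant of 0.359 h⁻¹ per unit of the charge. The ochre tail gives a first-order rate of 0.0724 h⁻¹. The tail follows activator: grey's tail rate is 2.46 times red's, for 2.31 times the equivalents.

The quotient is the crossover level, the fraction of the charge at which both routes run equally fast: 20.2%. A substrate molecule at fraction x takes the activator branch with chance c/(c+x), c being the crossover level. Summed over the charge, this reckoning puts 36.0% of beta down that branch. Gamma's feed should hold substrate near 28.6%, which sends 47.4%. Eta has half the crossover level until 20 h, which sends 24.9%. Theta starts without activator and is placed just below eta.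

Interpolating the red and grey readings at 48.0 h to 2.00 equiv gives 7.82% of ring, taken as the estimate for beta. With ring per branched substrate held fixed, gamma gets 10.3% and eta 5.42%.

The forecast named gamma, with 7% in eta, 6.5% in theta, 13% in gamma, higher than this reckoning, and 8.3% in beta, holding that “high substrate wastes material”.

Gamma gives 11.6%, the highest, against 8.57% in beta, 6.08% in eta and 4.98% in theta.

    activated form ⇌ ring (K = 0.720, k = 0.150 h⁻¹)
    substrate + activator → activated form (k = 1.30 L mol⁻¹ h⁻¹)
    activated form → side product (k = 0.0180 h⁻¹)
    2 substrate → homo dimer (k = 7.00 L mol⁻¹ h⁻¹)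
    substrate + activated form → open dimer (k = 0.530 L mol⁻¹ h⁻¹)

In theta, the homo dimer step used substrate 26 times as fast as the activator step at 2.47 h, and 0.097 times as fast at 50.0 h; the crossover level scaled by theta's 91.6% of activator, in percent of its own charge, is 18.5%, and the 1.65% of substrate there stands at 0.0892 of it. Homo dimer, counted by the substrate it holds, stood at 81.4% of the charge in theta at 50.0 h, against 56.2% in gamma.

The readings were generated by integration from invented constants, noise included.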